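## Structural features

The target 24 is pentacyclic: ring A is a cyclohexene with a methyl group on its trisubstituted C=C, ring B a seven-membered dienol lactone, ring C a benzene ring, ring D a 1,4-quinone fused linearly to ring C, and ring E a 1,1-dioxo-1,4-thiazine fused to the quinone C=C through S and N. Rings A and B share the quaternary carbon and the neighbouring sp2 carbon, whose exocyclic C=CH–O bond is the enol half of the lactone. Rings B and C share the two adjacent aromatic carbons that carry the lactone carbonyl and the quaternary carbon. The only stereocentre is this all-carbon quaternary (S) carbon (methyl, ring A CH2, ring A sp2 carbon, aryl carbon). It has no stereogenic neighbour, so only absolute configuration has to be controlled, but it lies between two fully substituted sp2 carbons and is hard to create late. The fragile groups are the dienyl ester (sensitive to acid, base and amines, and able to lose the position of its diene), the quinone and the vinylogous sulfonamide N–H. The real difficulties are the congested quaternary centre, the placing of S and N on the quinone (S next to the carbonyl on the ring C carbon para to the quaternary-bearing carbon, N next to the carbonyl para to the lactone-carbonyl-bearing carbon), and closure of the enol lactone with the C(CH3)=CH bond inside ring A. The key step uses the pattern of ring C: its two adjacent substituted carbons are the two carbons of an alkynoate whose propargylic carbon is the stereocentre, and its two C–H carbons and two ring D fusion carbons are the four carbons of an ortho-quinodimethane that already holds ring D as a hydroquinone dimethyl ether.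

## Logic of the disconnections

**24 ⇒ 19 + 20.** The C–S and C–N bonds joining ring E to the quinone are cut. All atoms of ring E are present in 20, and the vinylogous sulfonamide is the least robust part of 24, so it is added last. This removes a ring and both heteroatoms and leaves an unsubstituted quinone C=C. The forward step must place S on the quinone carbon β to the carbonyl that is para-related to the lactone carbonyl carbon. That is the more electrophilic β-position, because the other carbonyl is weakened by the para alkyl-bearing carbon. The sulfinate must therefore attack first, which requires a pH at which the amine is protonated; two oxidations must follow, and the dienyl ester must escape aminolysis.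

**19 ⇒ 18.** No skeletal bond is cut; two O–CH3 bonds are restored. A quinone would not survive the bases, iodide, hydride acceptor and acylating medium used earlier, whereas a 1,4-dimethoxyarene is inert to all of them. The forward oxidation must distinguish the electron-rich dimethoxynaphthalene from the dienyl ester.

**18 ⇒ 16 (through 17).** The acyl C–O bond of ring B is cut. The enol ester is the most labile bond of the skeleton, while its components, an aryl carboxyl and an enal, are robust. Ring B is thereby absent during cycloaddition and dehydrogenation. The forward step must acylate the dienol oxygen and remove a proton from the ring CH2, not the ring methyl, so that the C(CH3)=CH bond ends inside ring A.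

**16 ⇒ 15.** Two C–H bonds are restored, which takes ring C back to its 1,4-dihydro form, the direct cycloadduct. The forward step needs a mild hydride acceptor that leaves the enal untouched.

**15 ⇒ 10 + 13 (through 14).** The two bonds between the benzylic CH2 groups of ring C and the sp2 carbons bearing the ester and ring A are cut. These are the two bonds of a [4+2] addition of a quinodimethane to an alkyne. Ring D arrives complete and protected, and the stereocentre lies one bond outside the reacting system. The molecule falls into a chiral 16-carbon half and an achiral, symmetric 10-carbon half. The forward step requires a transient diene to be intercepted by a triple bond attached to a quaternary carbon, faster than it dimerises and in preference to the enal.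

**13 ⇒ 12 ⇒ 11.** Two C–Br bonds and then two O–CH3 bonds are removed, leading to a symmetric hydroquinone. The forward bromination must be benzylic and not nuclear.

**10 ⇒ 8 (through 9).** The bond between the alkyne and the carboxyl carbon is cut, and the enal is retraced to its methyl dienol ether. Carboxylation of a metal acetylide is the shortest way to the alkynoate but needs a strong base. The ring A aldehyde must therefore be masked at that moment and freed afterwards by acid, which an ester cleavable only by strong acid survives. Making the alkyne before the ring A aldehyde also means that two aldehydes never coexist.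

**8 ⇒ 7.** The exocyclic C=C is cut, removing one carbon and leaving a ketone. The forward olefination has to succeed on an enone with a quaternary α-carbon and in the presence of a terminal alkyne.

**7 ⇒ 6 ⇒ 5 ⇒ 4.** The ketone goes back to the silyl-protected carbinol, and the ethynyl group to a formyl group with removal of one carbon. The silyl ether is kept during the basic homologation so that the β-oxygenated aldehyde cannot undergo retro-aldol cleavage.

**4 ⇒ 2 + 3.** Two ring A bonds are cut, the one from the quaternary carbon to the oxygenated carbon and the CH2–CH2 bond. Ring A and the stereocentre then come from two small achiral pieces in one catalytic step. The forward cycloaddition must give the "ortho" orientation and discriminate the faces of the α-carbon of 3. The carbinol configuration does not matter.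

**2 ⇒ 1.** The O–Si bond is cut; the forward step is a γ-deprotonating silylation that must give the (E) enol ether.

## Other disconnections considered

**Alternative 1:** The cut is made in ring A, at the bond from the quaternary carbon to its CH2 and at the C=C that links ring A to the future lactone enol carbon. In the forward step 7-bromo-4-methoxy-1-methylnaphthalen-2-ol A1 would be deprotonated by KOH in the presence of a cinchona-derived quaternary ammonium salt, add through C1 to pent-1-en-3-one A2 in a dearomatising Michael reaction, and close ring A by aldol condensation in the same pot to give dienone A3.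
- In its favour: the stereocentre, ring A and ring C appear in one operation from flat materials, under simple conditions without cryogenics. The C=C(OCH3) unit of A3 is a latent form of both lactone carbons, since its oxidative cleavage would give the ring A aldehyde and the aryl ester at once. On these two points it is better than the chosen plan, which spends three steps on the ring A aldehyde and the ester carbon.
- Against it: ring A arrives in the wrong oxidation pattern. The ketone of A3 sits on the carbon that must become the ring CH=, and the alkene must move, so a deoxygenation with transposition is needed. The enol ether has to be cleaved in the presence of another alkene. Rings D and E are absent altogether, and building ring D from the bromine of A3 needs functionalisation of the adjacent C–H as well.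
- Comparison: the facial control rests on a chiral ion pair at a naphtholate carbon, with O-alkylation and incomplete facial control as the risks; the chosen plan relies on a Lewis-acid-bound enal, which is comparably demanding. In step count the redox corrections on ring A and the late construction of ring D are expected to outweigh the saving at the key step, whereas the chosen cycloaddition delivers ring D ready-made.

**Alternative 2:** The cut is the bond between the ring C carbon para to the quaternary-bearing carbon and the adjacent ring D carbon, preceded by the aryl–carbon bond at the other fusion carbon. In the forward sense aryl bromide A4, after halogen–magnesium exchange, would add to the carbonyl next to the nitrogen-bearing carbon of thiazine-fused cyclobutenedione A5 to give hydroxycyclobutenone A6. Heating A6 in toluene would open the four-membered ring to a vinylketene, whose ketene carbon closes onto the free ortho carbon to give hydroquinone A7.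
- In its favour: the positions of N and S are fixed by construction, because the aryl group enters at a defined carbonyl of A5. This is better than the chosen plan, where the same regiochemistry depends on pH-controlled chemoselectivity of 20 and a modest electronic bias in 19. The ring-forming step needs no reagent, and the route is convergent.
- Against it: A5 is a multi-step building block. The arylmagnesium species must be made beside a tert-butyl ester and an acid-labile dienol ether. Two ortho positions are free in A6, and only steric hindrance by the quaternary group directs closure to the required one. Boc removal, ester cleavage and lactonisation still follow on a molecule that already carries the sensitive ring E.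
- Comparison: the stereocentre and ring A must be made before the key step in both plans, so the two are equal there. Both key steps are pericyclic and thermally driven, but the chosen one forms ring C from simpler partners. Overall the step count is expected to be higher for this alternative because both of its partners are elaborate.

**Alternative 3:** The cut is made at the two ring A bonds of the dienophile carbons, as in step 2 of the chosen plan, but with the aryl group already attached. 2-Arylacrolein A8 would react with diene 2 under a triflimide-activated chiral B-aryl oxazaborolidine to give cycloadduct A9.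
- In its favour: rings C and D are complete before the stereocentre is made, and the third methoxy group of A8 marks the quinone carbon for nitrogen, which again fixes the N/S regiochemistry better than the chosen plan does. Diene and catalyst class are the same as in the chosen route, so the two are equal in the way the stereocentre is set.
- Against it: the formyl group on the quaternary carbon of A9 must be reduced to a methyl group, a neopentyl deoxygenation of two or three steps. In the chosen plan that formyl carbon is used constructively as an alkyne carbon. A8 is a twisted, hindered dienophile that is prone to polymerise, and facial control for 2-arylacroleins is less secure than for 3. The ketone homologation and lactonisation of the chosen route are still required.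
- Comparison: the step counts are expected to be similar. The chosen plan builds ring C later but more reliably, because its cycloaddition is driven by rearomatisation; the alternative shifts the risk to the asymmetric step itself.

Key step: step 10

Assumption: the sense of induction in step 2 is taken from the formyl C–H···O binding model for 2-substituted acroleins, under which the (S)-configured catalyst exposes the Re face of the α-carbon of 3; the Si-face addition needed for 4 is therefore assigned to the (R)-configured catalyst.

## Route

**Step 1**
Reactants: 1 (E)-2-methylbut-2-enal
Product: 2 tert-butyl{[(1E)-2-methylbuta-1,3-dien-1-yl]oxy}dimethylsilane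
Conditions: TBSOTf, Et3N, Et2O, 0 °C → rt
Reagents that add atoms: tert-butyldimethylsilyl trifluoromethanesulfonate, CC(C)(C)[Si](C)(C)OS(=O)(=O)C(F)(F)F
Why: Soft enolisation: silylation of the carbonyl oxygen followed by γ-deprotonation by Et3N gives the conjugated silyl dienol ether, and the preferred s-trans enal translates into the (E) enol ether needed for cycloaddition.

**Step 2**
Reactants: 2 tert-butyl{[(1E)-2-methylbuta-1,3-dien-1-yl]oxy}dimethylsilane; 3 methacrolein
Product: 4 (1R,2S)-2-{[tert-butyl(dimethyl)silyl]oxy}-1,3-dimethylcyclohex-3-ene-1-carbaldehyde (formyl and silyloxy cis)
Conditions: (R)-3,3-diphenyl-1-(2-methylphenyl)tetrahydro-1H,3H-pyrrolo[1,2-c][1,3,2]oxazaborole (15 mol %), Tf2NH (12 mol %), CH2Cl2, −78 °C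
Reagents that add atoms: none
Why: Lewis-acid-catalysed asymmetric Diels–Alder reaction: the protonated oxazaborolidine binds 3 at boron with a formyl C–H···O contact, a phenyl group screens one face of the s-trans enal, and the oxygen-bearing diene terminus bonds to the α-carbon (the "ortho" orientation imposed by the silyloxy donor). The quaternary centre is set by catalyst-controlled addition to the Si face of the α-carbon of 3; the carbinol centre follows from the endo transition state and is removed in step 5, so its ratio is of no consequence.

**Step 3**
Reactants: 4 (1R,2S)-2-{[tert-butyl(dimethyl)silyl]oxy}-1,3-dimethylcyclohex-3-ene-1-carbaldehyde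
Product: 5 tert-butyl{[(1S,6S)-6-ethynyl-2,6-dimethylcyclohex-2-en-1-yl]oxy}dimethylsilane
Conditions: dimethyl (1-diazo-2-oxopropyl)phosphonate, K2CO3, MeOH, 0 °C → rt
Reagents that add atoms: dimethyl (1-diazo-2-oxopropyl)phosphonate, CC(=O)C(=[N+]=[N-])P(=O)(OC)OC
Why: Seyferth–Gilbert homologation in its Ohira–Bestmann form: the diazomethylphosphonate anion adds to the aldehyde, and loss of phosphate and N2 gives an alkylidene carbene that rearranges to the terminal alkyne. The aldehyde has no α-hydrogen, and the silyl ether blocks retro-aldol cleavage in K2CO3/MeOH.

**Step 4**
Reactants: 5 tert-butyl{[(1S,6S)-6-ethynyl-2,6-dimethylcyclohex-2-en-1-yl]oxy}dimethylsilane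
Product: 6 (1S,6S)-6-ethynyl-2,6-dimethylcyclohex-2-en-1-ol
Conditions: Bu4NF, THF, 0 °C → rt
Reagents that add atoms: none
Why: Fluoride-induced cleavage of the Si–O bond, driven by the strong Si–F bond; alkyne and alkene are inert, and the carbinol configuration is of no consequence.

**Step 5**
Reactants: 6 (1S,6S)-6-ethynyl-2,6-dimethylcyclohex-2-en-1-ol
Product: 7 (6S)-6-ethynyl-2,6-dimethylcyclohex-2-en-1-one
Conditions: Dess–Martin periodinane, NaHCO3, CH2Cl2, 0 °C → rt
Reagents that add atoms: none
Why: Dess–Martin oxidation of a secondary allylic alcohol under buffered, non-acidic conditions; it removes the carbinol stereocentre, so that both diastereomers of 4 converge on one enone whose only stereocentre is the quaternary carbon.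

**Step 6**
Reactants: 7 (6S)-6-ethynyl-2,6-dimethylcyclohex-2-en-1-one
Product: 8 (5S)-5-ethynyl-6-(methoxymethylidene)-1,5-dimethylcyclohex-1-ene (either enol ether geometry)
Conditions: MeOCH2PPh3Cl, KN(SiMe3)2, THF, 0 °C → 50 °C
Reagents that add atoms: (methoxymethyl)triphenylphosphonium chloride, COC[P+](c1ccccc1)(c1ccccc1)c1ccccc1.[Cl-]
Why: Wittig olefination with a non-stabilised alkoxymethylene ylide; the ketone has no α-hydrogen on the quaternary side, the ethynyl group is a small substituent, and excess ylide compensates for reversible deprotonation of the alkyne. The enol ether geometry is irrelevant because it is lost in step 7.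

**Step 7**
Reactants: 8 (5S)-5-ethynyl-6-(methoxymethylidene)-1,5-dimethylcyclohex-1-ene
Product: 10 tert-butyl 3-[(1S)-2-formyl-1,3-dimethylcyclohex-2-en-1-yl]prop-2-ynoate, via alkynoate dienol ether 9 (not isolated)
Conditions: n-BuLi, THF, −78 °C; Boc2O, −78 → 0 °C; then 2 M HCl, THF, rt
Reagents that add atoms: di-tert-butyl dicarbonate, CC(C)(C)OC(=O)OC(=O)OC(C)(C)C; water, O
Why: n-BuLi removes only the alkyne proton at −78 °C and the acetylide is acylated by Boc2O (acetylide carboxylation) to give 9; the dienol ether is inert to both. Aqueous acid then hydrolyses the enol ether and equilibrates the aldehyde into conjugation with the tetrasubstituted C=C, while the tert-butyl ester tolerates dilute acid at room temperature.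

**Step 8**
Reactants: 11 2,3-dimethylbenzene-1,4-diol
Product: 12 1,4-dimethoxy-2,3-dimethylbenzene
Conditions: MeI, K2CO3, acetone, reflux, under N2
Reagents that add atoms: iodomethane, C[I]
Why: Williamson ether synthesis on both phenols; the inert atmosphere prevents air oxidation of the hydroquinone anion.

**Step 9**
Reactants: 12 1,4-dimethoxy-2,3-dimethylbenzene
Product: 13 2,3-bis(bromomethyl)-1,4-dimethoxybenzene
Conditions: N-bromosuccinimide (2.1 equiv), AIBN (cat.), PhCF3, 85 °C
Reagents that add atoms: N-bromosuccinimide, O=C1CCC(=O)N1Br
Why: Wohl–Ziegler bromination: bromine atoms abstract benzylic hydrogen, and in a non-polar solvent with a radical initiator side-chain substitution is favoured over electrophilic ring bromination; one bromine per methyl group is controlled by stoichiometry.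

**Step 10**
Reactants: 10 tert-butyl 3-[(1S)-2-formyl-1,3-dimethylcyclohex-2-en-1-yl]prop-2-ynoate; 13 2,3-bis(bromomethyl)-1,4-dimethoxybenzene
Product: 15 tert-butyl 3-[(1S)-2-formyl-1,3-dimethylcyclohex-2-en-1-yl]-5,8-dimethoxy-1,4-dihydronaphthalene-2-carboxylate, via ortho-quinodimethane 14 (not isolated)
Conditions: NaI (5 equiv), DMF, 70 °C, slow addition of 13 (2 equiv)
Reagents that add atoms: none
Why: Iodide converts 13 into the benzylic iodide and a second iodide induces 1,4-elimination with loss of I2 and halide, releasing the ortho-quinodimethane 14 at a low stationary concentration. 14 is a locked s-cis, electron-rich diene that regains a benzene ring on reaction, so it should add in a concerted, suprafacial [4+2] manner to the electron-poor triple bond of 10; the closest known reaction type is the Diels–Alder trapping of ortho-quinodimethanes from bis(bromomethyl)arenes with propiolates and acetylenedicarboxylates. Ring C is closed by this intermolecular cycloaddition, the two new C–C bonds (each benzylic CH2 to one alkyne carbon) forming together, and the former alkyne becomes the C2=C3 double bond of the 1,4-dihydronaphthalene 15. No stereocentre is created; the quaternary centre lies outside the reacting π-system, has no acidic neighbour and is not touched under these neutral conditions. Regiochemistry is not an issue because the two termini of 14 are equivalent. The selectivity needed is chemoselectivity for the alkynoate over the enal of 10, and the substrate secures it: the enal C=C is tetrasubstituted and buried in the ring next to the quaternary carbon, whereas the rod-like alkyne projects away from it and is activated by the ester. Rearomatisation of the dimethoxybenzene ring is the driving force that should compensate for the tertiary substituent on the alkyne, and slow addition of 13 limits dimerisation of 14. Any dehydrogenation of 15 by the I2 set free would only anticipate step 11.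

**Step 11**
Reactants: 15 tert-butyl 3-[(1S)-2-formyl-1,3-dimethylcyclohex-2-en-1-yl]-5,8-dimethoxy-1,4-dihydronaphthalene-2-carboxylate
Product: 16 tert-butyl 3-[(1S)-2-formyl-1,3-dimethylcyclohex-2-en-1-yl]-5,8-dimethoxynaphthalene-2-carboxylate
Conditions: DDQ (1.1 equiv), PhMe, rt
Reagents that add atoms: none
Why: DDQ abstracts a doubly activated (benzylic and allylic) hydride from the 1,4-dihydro ring and the cation loses a proton, the gain of a naphthalene ring driving the dehydrogenation; the enal, ester and quaternary centre are not affected at room temperature.

**Step 12**
Reactants: 16 tert-butyl 3-[(1S)-2-formyl-1,3-dimethylcyclohex-2-en-1-yl]-5,8-dimethoxynaphthalene-2-carboxylate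
Product: 18 (S)-dimethoxynaphthalene dienol lactone (rings A to D; seven-membered enol lactone between the C2 carboxyl of the 5,8-dimethoxynaphthalene and the enol oxygen of the ring A formyl carbon; ring A with endocyclic C(CH3)=CH and exocyclic C=CH–O), via naphthoic acid 17 (not isolated)
Conditions: CF3CO2H, CH2Cl2, rt; evaporate; Ac2O, NaOAc, 120 °C
Reagents that add atoms: none
Why: Acidolysis of the tert-butyl ester (loss of 2-methylpropene) frees acid 17 without a nucleophile. In Ac2O/NaOAc the mixed anhydride acylates the neighbouring aldehyde oxygen to give a cyclic acylal acetate, and loss of acetic acid across the conjugated system with removal of a ring CH2 proton (enol lactonisation in its dienol form) closes ring B. The buffered medium avoids Friedel–Crafts acylation of the dimethoxynaphthalene, and the endocyclic C(CH3)=CH isomer is the more substituted, more stable diene.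

**Step 13**
Reactants: 18 (S)-dimethoxynaphthalene dienol lactone
Product: 19 (S)-naphthoquinone dienol lactone (rings A to D; 18 with ring D as the 1,4-quinone)
Conditions: (NH4)2Ce(NO3)6 (2.5 equiv), MeCN–H2O, 0 °C, short reaction time
Reagents that add atoms: water, O
Why: Oxidative demethylation of a hydroquinone dimethyl ether by tetravalent cerium: single-electron oxidation of the electron-rich dimethoxynaphthalene, addition of water and loss of methanol give the quinone. The dienyl ester is much harder to oxidise, and the short contact at 0 °C limits its hydrolysis.

**Step 14**
Reactants: 19 (S)-naphthoquinone dienol lactone; 20 hypotaurine (2-aminoethanesulfinic acid)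
Product: 24 target CNP0348176.1, via sulfonyl hydroquinone 21 (not isolated), via sulfonyl quinone 22 (not isolated), via thiazine hydroquinone 23 (not isolated)
Conditions: MeCN–aqueous phosphate buffer (pH 7), air, rt
Reagents that add atoms: none
Why: At pH 7 the amine of 20 is protonated and only the sulfinate is nucleophilic; it adds through sulfur (sulfa-Michael addition) to the quinone carbon β to the more electrophilic carbonyl, the one on the ring C carbon para to the lactone carbonyl carbon, giving 21, which air reoxidises to 22. Intramolecular aza-Michael addition of the amine to the remaining quinone carbon (six-membered ring closure) gives 23, and a second air oxidation should deliver 24; this oxidative annulation of quinones with 20 is a known reaction type.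

## Compound list

1 | (E)-2-methylbut-2-enal | C/C=C(\C)C=O | starting material
2 | tert-butyl{[(1E)-2-methylbuta-1,3-dien-1-yl]oxy}dimethylsilane | C=C/C(C)=C/O[Si](C)(C)C(C)(C)C | intermediate
3 | methacrolein (2-methylprop-2-enal) | CC(=C)C=O | starting material
4 | (1R,2S)-2-{[tert-butyl(dimethyl)silyl]oxy}-1,3-dimethylcyclohex-3-ene-1-carbaldehyde | CC1=CCC[C@@](C)(C=O)[C@H]1O[Si](C)(C)C(C)(C)C | intermediate
5 | tert-butyl{[(1S,6S)-6-ethynyl-2,6-dimethylcyclohex-2-en-1-yl]oxy}dimethylsilane | CC1=CCC[C@@](C)(C#C)[C@H]1O[Si](C)(C)C(C)(C)C | intermediate
6 | (1S,6S)-6-ethynyl-2,6-dimethylcyclohex-2-en-1-ol | CC1=CCC[C@@](C)(C#C)[C@H]1O | intermediate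
7 | (6S)-6-ethynyl-2,6-dimethylcyclohex-2-en-1-one | CC1=CCC[C@@](C)(C#C)C1=O | intermediate
8 | (5S)-5-ethynyl-6-(methoxymethylidene)-1,5-dimethylcyclohex-1-ene | CC1=CCC[C@@](C)(C#C)C1=COC | intermediate
9 | tert-butyl 3-[(1S)-2-(methoxymethylidene)-1,3-dimethylcyclohex-3-en-1-yl]prop-2-ynoate | CC1=CCC[C@@](C)(C#CC(=O)OC(C)(C)C)C1=COC | intermediate
10 | tert-butyl 3-[(1S)-2-formyl-1,3-dimethylcyclohex-2-en-1-yl]prop-2-ynoate | CC(C)(C)OC(=O)C#C[C@]1(C)CCCC(C)=C1C=O | intermediate
11 | 2,3-dimethylbenzene-1,4-diol | Cc1c(O)ccc(O)c1C | starting material
12 | 1,4-dimethoxy-2,3-dimethylbenzene | COc1ccc(OC)c(C)c1C | intermediate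
13 | 2,3-bis(bromomethyl)-1,4-dimethoxybenzene | COc1ccc(OC)c(CBr)c1CBr | intermediate
14 | 1,4-dimethoxy-5,6-dimethylidenecyclohexa-1,3-diene (ortho-quinodimethane) | C=C1C(=C)C(OC)=CC=C1OC | intermediate
15 | tert-butyl 3-[(1S)-2-formyl-1,3-dimethylcyclohex-2-en-1-yl]-5,8-dimethoxy-1,4-dihydronaphthalene-2-carboxylate | CC(C)(C)OC(=O)C1=C(Cc2c(OC)ccc(OC)c2C1)[C@]1(C)CCCC(C)=C1C=O | intermediate
16 | tert-butyl 3-[(1S)-2-formyl-1,3-dimethylcyclohex-2-en-1-yl]-5,8-dimethoxynaphthalene-2-carboxylate | CC(C)(C)OC(=O)c1cc2c(OC)ccc(OC)c2cc1[C@]1(C)CCCC(C)=C1C=O | intermediate
17 | 3-[(1S)-2-formyl-1,3-dimethylcyclohex-2-en-1-yl]-5,8-dimethoxynaphthalene-2-carboxylic acid | OC(=O)c1cc2c(OC)ccc(OC)c2cc1[C@]1(C)CCCC(C)=C1C=O | intermediate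
18 | (S)-dimethoxynaphthalene dienol lactone (rings A to D, ring D as hydroquinone dimethyl ether) | CC1=CCC[C@]2(C)C1=COC(=O)c1cc3c(OC)ccc(OC)c3cc12 | intermediate
19 | (S)-naphthoquinone dienol lactone (rings A to D) | CC1=CCC[C@]2(C)C1=COC(=O)c1cc3c(cc12)C(=O)C=CC3=O | intermediate
20 | hypotaurine (2-aminoethanesulfinic acid) | NCCS(=O)O | starting material
21 | (S)-3-(2-aminoethylsulfonyl)hydroquinone of 19 (sulfonyl group next to the hydroxyl-bearing carbon on the ring C carbon para to the quaternary-bearing carbon) | CC1=CCC[C@]2(C)C1=COC(=O)c1cc3c(O)c(S(=O)(=O)CCN)cc(O)c3cc12 | intermediate
22 | (S)-3-(2-aminoethylsulfonyl)quinone (21 oxidised to the quinone) | CC1=CCC[C@]2(C)C1=COC(=O)c1cc3c(cc12)C(=O)C=C(C3=O)S(=O)(=O)CCN | intermediate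
23 | (S)-thiazine-fused hydroquinone (24 with ring D as hydroquinone) | CC1=CCC[C@]2(C)C1=COC(=O)c1cc3c(O)c4c(c(O)c3cc12)NCCS4(=O)=O | intermediate
24 | CNP0348176.1, (S)-configured pentacyclic thiazine-dioxide-fused naphthoquinone dienol lactone | CC1=CCC[C@]2(C)C1=COC(=O)c1cc3c(cc12)C(=O)C1=C(C3=O)S(=O)(=O)CCN1 | target

## Step count and least certain steps

Total: 14 steps. Longest linear sequence: 12 steps (steps 1 to 7 and 10 to 14); steps 8 and 9 form the short second branch.

**Step 10 (key step).** The most likely failure is dimerisation or oligomerisation of the transient diene outrunning its addition to a triple bond that carries a quaternary carbon; iodine-mediated side reactions in hot DMF are a second concern.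
- Fallback: it sets out from 13 and changes the way the diene is generated.
- 13 is treated with HOCH2SO2Na and Bu4NBr in DMF to give the cyclic sulfinate 5,8-dimethoxy-1,4-dihydro-2,3-benzoxathiine 3-oxide F1.
- F1 is heated with 10 in toluene at about 100 °C, where it should extrude SO2 slowly and release 14 under neutral, halogen-free conditions at a very low concentration.
- The route is rejoined at 15.

**Step 2.** The silyl dienol ether may be lost by protodesilylation or by Mukaiyama-type addition to the activated aldehyde under the strongly Lewis acidic catalyst, and facial discrimination may be incomplete.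
- Fallback: it sets out from 2 and 3 and replaces catalysis by resolution.
- Thermal cycloaddition in toluene at 90 °C gives the racemic cis cycloadduct F2.
- The operations of steps 3 and 4 convert it into the racemic alkyne silyl ether F3 and the racemic alcohol F4.
- Esterification with (S)-2-methoxy-2-phenylacetic acid (dicyclohexylcarbodiimide, DMAP) gives the diastereomeric esters, the (S)-O-methylmandelate of 6 F5 and the (S)-O-methylmandelate of the enantiomer of 6 F6, which are separated by chromatography.
- Methanolysis of F5 (K2CO3, MeOH) returns the route to 6.

**Step 6.** Carbonyl addition may be slow or fail because of the quaternary α-carbon, with γ-deprotonation of the enone competing.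
- Fallback: it sets out from 7 and uses a small organolithium followed by a separate elimination.
- Methoxy(trimethylsilyl)methyllithium (from (methoxymethyl)trimethylsilane and sec-BuLi, 2.2 equiv, THF, −78 °C) adds 1,2 to give the β-hydroxysilane (6S)-6-ethynyl-1-[methoxy(trimethylsilyl)methyl]-2,6-dimethylcyclohex-2-en-1-ol F7.
- KH in THF effects Peterson elimination, and the route is rejoined at 8.

**Step 12.** The dienol may be O-acetylated intermolecularly in place of ring closure, or the proton may be lost from the ring methyl group, which would place the alkene outside ring A.
- Fallback: it sets out from 17, isolated by evaporation after the acidolysis of 16.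
- (COCl)2 with catalytic DMF in CH2Cl2 at 0 °C gives the cyclic chloro-lactone (pseudo-acid chloride) F8.
- Et3N at 0 °C → rt then effects a discrete 1,4-dehydrochlorination with no external acylating agent present.
- The route is rejoined at 18.

**Step 14.** The amine may attack before the sulfinate, or the sulfinate may attack the other quinone carbon, either of which exchanges the positions of N and S; aminolysis of the dienyl ester is a further risk.
- Fallback: it sets out from 19 and separates the two bond formations.
- Sodium 2-[(tert-butoxycarbonyl)amino]ethanesulfinate in buffered aqueous MeCN under air, with the sulfinate as the only nucleophile, gives the N-Boc sulfonyl quinone F9, which is purified from any regioisomer.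
- Brief treatment with CF3CO2H in CH2Cl2 at 0 °C removes the Boc group and rejoins the route at 22, which is cyclised and oxidised in pH 7 buffer under air to 24.

## Further compounds

F1 | step 10 | 5,8-dimethoxy-1,4-dihydro-2,3-benzoxathiine 3-oxide | COc1ccc(OC)c2c1COS(=O)C2
F2 | step 2 | racemic cis-2-{[tert-butyl(dimethyl)silyl]oxy}-1,3-dimethylcyclohex-3-ene-1-carbaldehyde (both enantiomers) | CC1=CCC[C@@](C)(C=O)[C@H]1O[Si](C)(C)C(C)(C)C.CC1=CCC[C@](C)(C=O)[C@@H]1O[Si](C)(C)C(C)(C)C
F3 | step 2 | racemic cis-tert-butyl[(6-ethynyl-2,6-dimethylcyclohex-2-en-1-yl)oxy]dimethylsilane (both enantiomers) | CC1=CCC[C@@](C)(C#C)[C@H]1O[Si](C)(C)C(C)(C)C.CC1=CCC[C@](C)(C#C)[C@@H]1O[Si](C)(C)C(C)(C)C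
F4 | step 2 | racemic cis-6-ethynyl-2,6-dimethylcyclohex-2-en-1-ol (both enantiomers) | CC1=CCC[C@@](C)(C#C)[C@H]1O.CC1=CCC[C@](C)(C#C)[C@@H]1O
F5 | step 2 | (1S,6S)-6-ethynyl-2,6-dimethylcyclohex-2-en-1-yl (S)-2-methoxy-2-phenylacetate | CC1=CCC[C@@](C)(C#C)[C@H]1OC(=O)[C@@H](OC)c1ccccc1
F6 | step 2 | (1R,6R)-6-ethynyl-2,6-dimethylcyclohex-2-en-1-yl (S)-2-methoxy-2-phenylacetate | CC1=CCC[C@](C)(C#C)[C@@H]1OC(=O)[C@@H](OC)c1ccccc1
F7 | step 6 | (6S)-6-ethynyl-1-[methoxy(trimethylsilyl)methyl]-2,6-dimethylcyclohex-2-en-1-ol (mixture at the two new centres) | CC1=CCC[C@@](C)(C#C)C1(O)C(OC)[Si](C)(C)C
F8 | step 12 | (S)-cyclic chloro-lactone of 17 (seven-membered ring Ar–C(=O)–O–CHCl– on the ring A sp2 carbon; ring A C(CH3)=C tetrasubstituted) | CC1=C2C(Cl)OC(=O)c3cc4c(OC)ccc(OC)c4cc3[C@]2(C)CCC1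
F9 | step 14 | (S)-3-{2-[(tert-butoxycarbonyl)amino]ethylsulfonyl}quinone (N-Boc derivative of 22) | CC1=CCC[C@]2(C)C1=COC(=O)c1cc3c(cc12)C(=O)C=C(C3=O)S(=O)(=O)CCNC(=O)OC(C)(C)C
A1 | alternative 1 | 7-bromo-4-methoxy-1-methylnaphthalen-2-ol | Cc1c(O)cc(OC)c2ccc(Br)cc12
A2 | alternative 1 | pent-1-en-3-one | CCC(=O)C=C
A3 | alternative 1 | (4aS)-6-bromo-9-methoxy-1,4a-dimethyl-4,4a-dihydrophenanthren-2(3H)-one | CC1=C2C=C(OC)c3ccc(Br)cc3[C@]2(C)CCC1=O
A4 | alternative 2 | tert-butyl 4-bromo-2-[(1S)-2-(methoxymethylidene)-1,3-dimethylcyclohex-3-en-1-yl]benzoate | COC=C1C(C)=CCC[C@@]1(C)c1cc(Br)ccc1C(=O)OC(C)(C)C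
A5 | alternative 2 | tert-butyl 7,8-dioxo-2-thia-5-azabicyclo[4.2.0]oct-1(6)-ene-5-carboxylate 2,2-dioxide | O=C1C(=O)C2=C1S(=O)(=O)CCN2C(=O)OC(C)(C)C
A6 | alternative 2 | tert-butyl 7-aryl-7-hydroxy-8-oxo-2-thia-5-azabicyclo[4.2.0]oct-1(6)-ene-5-carboxylate 2,2-dioxide, aryl = 4-(tert-butoxycarbonyl)-3-[(1S)-2-(methoxymethylidene)-1,3-dimethylcyclohex-3-en-1-yl]phenyl | COC=C1C(C)=CCC[C@@]1(C)c1cc(ccc1C(=O)OC(C)(C)C)C1(O)C(=O)C2=C1N(C(=O)OC(C)(C)C)CCS2(=O)=O
A7 | alternative 2 | ring D hydroquinone with N-Boc thiazine dioxide, tert-butyl ester and methyl dienol ether, (S) at the quaternary carbon | COC=C1C(C)=CCC[C@@]1(C)c1cc2c(O)c3N(C(=O)OC(C)(C)C)CCS(=O)(=O)c3c(O)c2cc1C(=O)OC(C)(C)C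
A8 | alternative 3 | tert-butyl 5,6,8-trimethoxy-3-(3-oxoprop-1-en-2-yl)naphthalene-2-carboxylate | C=C(C=O)c1cc2c(OC)c(OC)cc(OC)c2cc1C(=O)OC(C)(C)C
A9 | alternative 3 | tert-butyl 3-(2-{[tert-butyl(dimethyl)silyl]oxy}-1-formyl-3-methylcyclohex-3-en-1-yl)-5,6,8-trimethoxynaphthalene-2-carboxylate, formyl and silyloxy cis | CC1=CCC[C@@](C=O)(c2cc3c(OC)c(OC)cc(OC)c3cc2C(=O)OC(C)(C)C)[C@@H]1O[Si](C)(C)C(C)(C)C
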